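## Analysis of the target

The target (18) is 6,8-diprenylquercetin, a flavonol in which ring A is the benzo ring (C4a, C5, C6, C7, C8, C8a), ring C is the 4-pyranone (O1, C2, C3, C4) with a hydroxyl on C3, and ring B is a 3,4-dihydroxyphenyl group on C2. There is no stereocentre, and both side-chain alkenes end in two identical methyl groups, so no configuration has to be set. The sensitive groups are the two prenyl groups on C6 and C8, which flank the 7-OH (C6 also the 5-OH): under acid they close to 2,2-dimethylchromans, and electrophilic oxidants attack them. The catechol and the 3-hydroxy-4-pyranone are oxidised in aerated base and bind metals. The difficulty is the hexasubstituted ring A: two C-prenyl groups cannot be put cleanly onto a preformed phloroglucinol or flavonol ring, because O-alkylation, over-alkylation and geminal dialkylation compete and C6 and C8 are hard to tell apart. The route rests on ring A being an acylphloroglucinol: C4a carries the acyl carbon C4, C5, C7 and C8a carry oxygen, and C6 and C8 carry the prenyl groups. This is the pattern left when a linear 3,5,7-trioxo ester is folded by a Claisen condensation; in that chain the prenyl-bearing carbons are ordinary α-carbons between carbonyl groups, and the C3 oxygen of ring C is the terminal oxygen of the chain.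

## Retrosynthetic reasoning

**18 from 17.** The last operation removes the three methoxymethyl groups on O3, O3' and O4'. The 5-OH and 7-OH are never protected: they are formed free in the ring-A step and one ortho hydroxyl is needed free for ring C. One acetal type on all three oxygens allows a single final deprotection.

**17 from 10 and 15.** Ring C is opened at O1–C2 and C2–C3 (Allan–Robinson disconnection). The ketone carbon of 10 is C4 and its α-carbon, which already carries the protected oxygen, is C3, so the flavonol oxidation level is present from the start and no later oxidation next to the prenyl groups is needed. Ring A of 10 is symmetric about the acyl axis, so either ortho hydroxyl gives the same flavone. The forward reaction must C-aroylate the α-carbon, cyclodehydrate, and then lose the O-aroyl group that ends up on O7 (intermediate 16).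

**15 from 13 and 14, 14 from 13, and 13 from 11.** The anhydride is cut at its central acyl–oxygen bond into the carboxylic acid 13 and the acid chloride 14, so that it is assembled from a nucleophilic and an electrophilic partner. Chloride 14 is made from a second portion of 13 under neutral conditions that the acetals tolerate. Acid 13 comes from acid 11 by exhaustive acetal protection through ester 12 and selective cleavage of the ester.

**10 from 9 (key disconnection).** The C4a–C5 bond of ring A is cut, which unfolds the arene into the open-chain ester 9. The cut is made here because it turns the hexasubstituted arene into a chain whose substitution pattern is set by ordinary enolate chemistry, and because the ring then closes through a carbanion flanked by two carbonyl groups attacking an ester. The forward step must fold 9 in the Claisen sense (chain C6 onto C1) and not in an aldol sense.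

**9 from 6 and 8.** The chain is cut between C6 and C7. The terminal methyl group of 6 is the nucleophile and the ester 8 delivers C7, C8 and the protected oxygen. This keeps the oxygenated two-carbon piece as a simple ester made in one step from 7 and avoids a masked β-keto acid building block. The forward reaction is a terminal acylation of the polyanion of 6.

**6 from 4 and 5.** The chain is cut between C4 and C5. The γ-carbanion of the dianion of 4 is acylated by the amide 5, which adds the acetyl unit (C5 and C6).

**4 from 3 and 2, and 3 from 1 and 2.** Both prenyl groups are traced back to bromide 2. One is placed on the γ-carbon of 1 through its dianion and the other on the α-carbon of 3 through its enolate. Carbon alkylation of β-keto ester anions by a primary allylic bromide is regiochemically unambiguous, so the O- versus C-alkylation problem of a phenol does not arise.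

## Alternatives that were turned down

Alternative 1: double Suzuki–Miyaura prenylation.
- Disconnection and key step: the bonds from C6 and C8 to the allylic methylene carbons are cut. The diiodide A2, 6,8-diiodo-3,5,7-tris(methoxymethoxy)-2-[3,4-bis(methoxymethoxy)phenyl]chromen-4-one, would be coupled twice with the prenylboronic ester A3 under Pd(OAc)2, a bulky dialkylbiarylphosphine and K3PO4, to give the pentakis(methoxymethyl) ether A1.
- For: A2 should be reachable in about two steps from quercetin A4, whose only free ring-A positions are C6 and C8. The whole sequence would be about four steps against eleven here, and ring A, ring C and the oxidation pattern are bought ready-made. On step economy this alternative is clearly stronger.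
- Against: an allylboron reagent transmetalates with allylic transposition, and the allylpalladium intermediate can eliminate at either end, giving the linear prenyl or the branched 1,1-dimethylallyl group. The linear outcome is needed twice, at carbons that each sit between two ortho oxygen substituents, where reductive elimination is slow and protodeiodination competes. Mono-coupled and linear/branched mixed products would differ very little in polarity. Five acetals would then have to be removed with acid next to the prenyl groups.
- Comparison: the chosen route is longer, but it fixes the linear prenyl regiochemistry by SN2 alkylation of enolates, needs no ligand-controlled selectivity at crowded positions and no precious metal.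

Alternative 2: carbene-catalysed benzoin closure.
- Disconnection and key step: the C3–C4 bond of ring C is cut. A triazolium-derived N-heterocyclic carbene would convert one aldehyde of the dialdehyde A6 into an acyl-anion equivalent that adds to the other, closing ring C as the racemic trans-dihydroflavonol A5.
- For: the closure is catalytic, runs near room temperature, and installs the C3 oxygen. It is milder than the hot Allan–Robinson step used here, and on that point it is stronger.
- Against: A5 is a dihydroflavonol, so a C2–C3 dehydrogenation in the presence of two prenyl groups must follow, and two stereocentres are made only to be destroyed. A6 contains an α-aryl-α-aryloxy aldehyde with a very acidic α-hydrogen, which is prone to enolisation and self-condensation. The aryl aldehyde that must form the acyl-anion equivalent is flanked by two ortho substituents, while the aliphatic aldehyde is the more reactive one. Ring A with both prenyl groups must already exist, so the central problem is only moved back.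
- Comparison: the sequence would be longer than the chosen one and leaves the ring-A problem unsolved, whereas the chosen key step builds ring A with its substitution pattern.

Alternative 3: carbonylative alkyne annulation.
- Disconnection and key step: the C4a–C4, C4–C3 and O1–C2 bonds are cut. The iodide A8, 2-iodo-4,6-bis(3-methylbut-2-enyl)benzene-1,3,5-triyl triacetate, carbon monoxide A10 and the alkyne A9 would combine under PdCl2(PPh3)2 in diethylamine to give the flavone A7.
- For: three bonds and ring C are formed in one convergent catalytic operation, and ring B arrives as a simple alkyne. On convergence it is stronger than the chosen route.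
- Against: A7 has no oxygen on C3. Hydroxylating C3 afterwards, by epoxidation of the C2–C3 bond or by metalation and oxidation, collides with the two electron-rich prenyl alkenes, which react with electrophilic oxidants faster than the enone. A8 is a hexasubstituted aryl iodide with two ortho acetoxy groups, so oxidative addition and the insertion of carbon monoxide A10 are hindered. A8 again presupposes a doubly C-prenylated phloroglucinol. Closure to a five-membered aurone ring competes with the six-membered closure.
- Comparison: the chosen route carries the C3 oxygen in the chain from the start and never has to oxidise in the presence of the prenyl groups.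

Key step: step 6

Assumption: compound 4 is racemic and compounds 6 and 9 are handled as mixtures of epimers and keto–enol tautomers; this has no consequence because C2 and C4 of the chain become sp2 carbons of ring A in step 6.

## Route

Step 1
Reactants: 1 methyl acetoacetate (methyl 3-oxobutanoate); 2 1-bromo-3-methylbut-2-ene (prenyl bromide)
Product: 3 methyl 7-methyl-3-oxooct-6-enoate
Conditions: NaH, THF, 0 °C; n-BuLi, 0 °C; then 2, 0 °C → rt; aq NH4Cl
Reagents that add atoms: none
Why: γ-Alkylation of the acetoacetate dianion; the terminal carbanion is the more nucleophilic site and displaces bromide at the primary allylic carbon by SN2, so only the linear prenyl group should be introduced.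

Step 2
Reactants: 3 methyl 7-methyl-3-oxooct-6-enoate; 2 1-bromo-3-methylbut-2-ene
Product: 4 methyl 7-methyl-2-(3-methylbut-2-enyl)-3-oxooct-6-enoate (racemic)
Conditions: K2CO3, acetone, reflux
Reagents that add atoms: none
Why: C-Alkylation of a β-keto ester enolate with a soft allylic bromide; the C2 stereocentre is not controlled and is erased in step 6.

Step 3
Reactants: 4 methyl 7-methyl-2-(3-methylbut-2-enyl)-3-oxooct-6-enoate; 5 N-methoxy-N-methylacetamide
Product: 6 methyl 3,5-dioxo-2,4-bis(3-methylbut-2-enyl)hexanoate (mixture of diastereomers and enol tautomers)
Conditions: LiN(iPr)2 (2.2 equiv), THF, −78 → 0 °C; then 5, −78 → 0 °C; aq NH4Cl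
Reagents that add atoms: none
Why: Acylation of a β-keto ester dianion at its γ-carbon (C4) by an N-methoxy-N-methylamide; the chelated tetrahedral adduct should persist until work-up, so the more acidic product cannot quench unreacted dianion, and the new C4 stereocentre is irrelevant.

Step 4
Reactants: 7 methyl glycolate (methyl 2-hydroxyacetate)
Product: 8 methyl 2-(methoxymethoxy)acetate
Conditions: MOMCl, iPr2NEt, CH2Cl2, 0 °C → rt
Reagents that add atoms: chloromethyl methyl ether, COCCl
Why: Standard acetal protection of a primary alcohol by O-alkylation with an α-chloro ether under amine base.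

Step 5
Reactants: 6 methyl 3,5-dioxo-2,4-bis(3-methylbut-2-enyl)hexanoate; 8 methyl 2-(methoxymethoxy)acetate
Product: 9 methyl 8-(methoxymethoxy)-3,5,7-trioxo-2,4-bis(3-methylbut-2-enyl)octanoate (mixture of epimers and enol tautomers, used crude)
Conditions: LiN(iPr)2 (4.2 equiv), THF, −78 → 0 °C; then 8, −78 → −30 °C; AcOH, −78 °C; cold aqueous work-up
Reagents that add atoms: none
Why: Terminal acylation of a 3,5-dioxo ester trianion; after C2 and C4 are enolised the C6 methyl carbanion is the only strongly nucleophilic carbon, and the α-alkoxy ester 8 is an activated acyl donor; the extra equivalent of base covers the additional acidic site of the product.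

Step 6
Reactants: 9 methyl 8-(methoxymethoxy)-3,5,7-trioxo-2,4-bis(3-methylbut-2-enyl)octanoate
Product: 10 2-(methoxymethoxy)-1-[2,4,6-trihydroxy-3,5-bis(3-methylbut-2-enyl)phenyl]ethanone
Conditions: Mg(OMe)2 (5 equiv), MeOH, rt → 60 °C, Ar (degassed); cold 0.5 M HCl to pH 3–4
Reagents that add atoms: none
Why: Mg(OMe)2 should convert 9 into a magnesium polyenolate in which chelation holds the 3,5,7-tricarbonyl array cisoid, so that C6, the only unsubstituted doubly activated methylene, lies within reach of the C1 ester. C6 adds to the ester carbonyl in a 6-exo-trig Claisen (Dieckmann-type) closure that forms the future C4a–C5 bond, methoxide leaves, and the 2-acylcyclohexane-1,3,5-trione enolises three times to the arene; this irreversible aromatisation drains the reversible equilibria. The closest known reaction type is the Mg(OMe)2-mediated Claisen cyclisation of 3,5,7-trioxoalkanoates, and of the corresponding 6-(2-oxoalkyl)-4-hydroxypyran-2-ones, to 2-acylphloroglucinols; the two α-alkyl groups are the only extension. No stereocentre is formed, and the C2 and C4 stereocentres of 9 become sp2 carbons. The step needs Claisen over aldol selectivity: the aldol of C2 onto the C7 ketone would give a quaternary C2 that cannot dehydrate to an arene and so reverts, and the aldol of C8 onto C3 is disfavoured because C8 is only singly activated and C3 is masked as a chelated enolate. Lactonisation through the C5 enol oxygen is reversible in methanolic methoxide and feeds the same product. The methoxymethyl ether and the prenyl alkenes are inert to the basic medium, and exclusion of air protects the electron-rich product.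

Step 7
Reactants: 11 3,4-dihydroxybenzoic acid
Product: 13 3,4-bis(methoxymethoxy)benzoic acid, via methoxymethyl ester 12 (not isolated)
Conditions: MOMCl (3.5 equiv), iPr2NEt, DMF, 0 °C → rt; then NaOH, MeOH/H2O, rt; cold dilute HCl to pH 4
Reagents that add atoms: chloromethyl methyl ether, COCCl; sodium hydroxide, [Na+].[OH-]
Why: Exhaustive O-alkylation protects both phenols and the carboxyl group; hydroxide then cleaves only the acyl–oxygen bond of the methoxymethyl ester, because aryl acetals are stable to base.

Step 8
Reactants: 13 3,4-bis(methoxymethoxy)benzoic acid
Product: 14 3,4-bis(methoxymethoxy)benzoyl chloride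
Conditions: half of the batch of 13; 1-chloro-N,N,2-trimethylprop-1-en-1-amine (1.1 equiv), CH2Cl2, 0 °C → rt; concentrated, used crude
Reagents that add atoms: 1-chloro-N,N,2-trimethylprop-1-en-1-amine, CC(C)=C(Cl)N(C)C
Why: Neutral conversion of a carboxylic acid into its chloride by an α-chloroenamine: the acid adds to the reagent to give an acyloxyiminium chloride, and chloride then attacks the acyl carbon and releases the amide. No free HCl is formed, so the aryl acetals should survive.

Step 9
Reactants: 13 3,4-bis(methoxymethoxy)benzoic acid; 14 3,4-bis(methoxymethoxy)benzoyl chloride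
Product: 15 3,4-bis(methoxymethoxy)benzoic anhydride
Conditions: second half of 13, Et3N (1.2 equiv), CH2Cl2, 0 °C; then 14, 0 °C → rt; cold aq NaHCO3 wash
Reagents that add atoms: none
Why: Nucleophilic acyl substitution of the acid chloride by the triethylammonium carboxylate gives the symmetrical anhydride; the amine binds the chloride as its ammonium salt, so the acetals never meet acid.

Step 10
Reactants: 10 2-(methoxymethoxy)-1-[2,4,6-trihydroxy-3,5-bis(3-methylbut-2-enyl)phenyl]ethanone; 15 3,4-bis(methoxymethoxy)benzoic anhydride
Product: 17 5,7-dihydroxy-3-(methoxymethoxy)-2-[3,4-bis(methoxymethoxy)phenyl]-6,8-bis(3-methylbut-2-enyl)chromen-4-one, via 7-O-aroyl flavone 16 (not isolated)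
Conditions: 15 (4 equiv), Et3N, 150 °C, sealed tube, Ar; then KOH, MeOH/H2O, 60 °C, Ar; AcOH
Reagents that add atoms: none
Why: Allan–Robinson flavone synthesis with an ω-alkoxy ketone: O-aroylation, transfer of the aroyl group to the α-carbon through the enolate (Baker–Venkataraman-type shift), attack of the ortho hydroxyl on the new ketone and dehydration close ring C with the C3 oxygen in place. The two ortho hydroxyls of 10 are equivalent, so one flavone results; hydroxide then removes the O-aroyl group on O7 (and any on O5), while the acetals tolerate the basic medium throughout.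

Step 11
Reactants: 17 5,7-dihydroxy-3-(methoxymethoxy)-2-[3,4-bis(methoxymethoxy)phenyl]-6,8-bis(3-methylbut-2-enyl)chromen-4-one
Product: 18 3,5,7-trihydroxy-2-(3,4-dihydroxyphenyl)-6,8-bis(3-methylbut-2-enyl)chromen-4-one (target)
Conditions: HCl (1 M) in MeOH, 45 °C, Ar; stopped as soon as 17 is consumed
Reagents that add atoms: none
Why: Acid-catalysed acetal exchange with methanol releases the three hydroxyls as dimethoxymethane is formed; dilute acid, moderate temperature and short contact are chosen because acetal cleavage is expected to be faster than protonation of the trisubstituted alkenes.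

## Compound list

1 | methyl acetoacetate (methyl 3-oxobutanoate) | COC(=O)CC(C)=O | starting material
2 | 1-bromo-3-methylbut-2-ene (prenyl bromide) | CC(C)=CCBr | starting material
3 | methyl 7-methyl-3-oxooct-6-enoate | COC(=O)CC(=O)CCC=C(C)C | intermediate
4 | methyl 7-methyl-2-(3-methylbut-2-enyl)-3-oxooct-6-enoate (racemic) | COC(=O)C(CC=C(C)C)C(=O)CCC=C(C)C | intermediate
5 | N-methoxy-N-methylacetamide | CC(=O)N(C)OC | starting material
6 | methyl 3,5-dioxo-2,4-bis(3-methylbut-2-enyl)hexanoate (mixture of diastereomers) | COC(=O)C(CC=C(C)C)C(=O)C(CC=C(C)C)C(C)=O | intermediate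
7 | methyl glycolate (methyl 2-hydroxyacetate) | COC(=O)CO | starting material
8 | methyl 2-(methoxymethoxy)acetate | COCOCC(=O)OC | intermediate
9 | methyl 8-(methoxymethoxy)-3,5,7-trioxo-2,4-bis(3-methylbut-2-enyl)octanoate (mixture of epimers) | COCOCC(=O)CC(=O)C(CC=C(C)C)C(=O)C(CC=C(C)C)C(=O)OC | intermediate
10 | 2-(methoxymethoxy)-1-[2,4,6-trihydroxy-3,5-bis(3-methylbut-2-enyl)phenyl]ethanone | COCOCC(=O)c1c(O)c(CC=C(C)C)c(O)c(CC=C(C)C)c1O | intermediate
11 | 3,4-dihydroxybenzoic acid | O=C(O)c1ccc(O)c(O)c1 | starting material
12 | methoxymethyl 3,4-bis(methoxymethoxy)benzoate | COCOC(=O)c1ccc(OCOC)c(OCOC)c1 | intermediate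
13 | 3,4-bis(methoxymethoxy)benzoic acid | OC(=O)c1ccc(OCOC)c(OCOC)c1 | intermediate
14 | 3,4-bis(methoxymethoxy)benzoyl chloride | O=C(Cl)c1ccc(OCOC)c(OCOC)c1 | intermediate
15 | 3,4-bis(methoxymethoxy)benzoic anhydride | COCOc1ccc(cc1OCOC)C(=O)OC(=O)c1ccc(OCOC)c(OCOC)c1 | intermediate
16 | 5-hydroxy-3-(methoxymethoxy)-2-[3,4-bis(methoxymethoxy)phenyl]-6,8-bis(3-methylbut-2-enyl)-4-oxochromen-7-yl 3,4-bis(methoxymethoxy)benzoate | CC(C)=CCc1c(OC(=O)c4ccc(OCOC)c(OCOC)c4)c(CC=C(C)C)c2oc(-c3ccc(OCOC)c(OCOC)c3)c(OCOC)c(=O)c2c1O | intermediate
17 | 5,7-dihydroxy-3-(methoxymethoxy)-2-[3,4-bis(methoxymethoxy)phenyl]-6,8-bis(3-methylbut-2-enyl)chromen-4-one | CC(C)=CCc1c(O)c(CC=C(C)C)c2oc(-c3ccc(OCOC)c(OCOC)c3)c(OCOC)c(=O)c2c1O | intermediate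
18 | 3,5,7-trihydroxy-2-(3,4-dihydroxyphenyl)-6,8-bis(3-methylbut-2-enyl)chromen-4-one | CC(C)=CCc1c(O)c(CC=C(C)C)c2oc(-c3ccc(O)c(O)c3)c(O)c(=O)c2c1O | target

## Step count and least certain steps

Total: 11 steps. Longest linear sequence: 7 steps (steps 1, 2, 3, 5, 6, 10, 11, from methyl acetoacetate).

**Step 6 (key step).** The open chain is most likely to be lost before it folds. Its C2 and C4 carbons are tertiary, so the chain is less fully enolised and less tightly chelated than an unsubstituted trioxo ester. The exposed 1,3-dicarbonyl links can then be cleaved by methoxide (retro-Claisen), and closure through the C5 enol oxygen or aldol closure of C8 onto C3 can divert material. The fallback replaces direct folding of the labile chain by a ring transformation of an isolable heterocycle. It sets out from 9: catalytic DBU in toluene at room temperature should lactonise it deliberately to 4-hydroxy-6-[3-(methoxymethoxy)-2-oxopropyl]-3,5-bis(3-methylbut-2-enyl)pyran-2-one F1. In F1 carbons C1 to C5 are locked as an acidic, nucleophile-resistant pyranone that can be purified and stored. Heating F1 with Mg(OMe)2 in methanol should reopen the lactone on the magnesium template, where the Claisen closure gives 10, at which the route is rejoined.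

**Step 5.** Proton transfer is the main threat: the trianion can deprotonate the α-methylene of ester 8 or be quenched by the more acidic product, and the resulting polyanion may cyclise in an uncontrolled mode on warming. The fallback replaces acylation by aldol addition and oxidation and sets out from 6 and 8. Ester 8 would be reduced with iBu2AlH in CH2Cl2 at −78 °C to 2-(methoxymethoxy)acetaldehyde F2. The trianion of 6 should add to F2 at −78 °C much faster than it can exchange protons, and the aldolate is not acidic, giving methyl 7-hydroxy-8-(methoxymethoxy)-3,5-dioxo-2,4-bis(3-methylbut-2-enyl)octanoate F3. Oxidation of this β-hydroxy ketone with IBX in ethyl acetate would return the route to 9.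

**Step 10.** At 150 °C the electron-rich, air-sensitive phenol 10 may decompose, acetal groups may be lost in the hot carboxylic acid/ammonium carboxylate melt, and C-aroylation at the hindered α-oxygenated ketone may remain incomplete. The fallback is a stepwise low-temperature Baker–Venkataraman sequence that sets out from 10 and 15. Aroylation with 15, Et3N and catalytic DMAP in CH2Cl2 at room temperature should give 2-[2-(methoxymethoxy)acetyl]-4,6-bis(3-methylbut-2-enyl)benzene-1,3,5-triyl tris[3,4-bis(methoxymethoxy)benzoate] F4. LiN(SiMe3)2 in THF at −78 → 0 °C would shift one ortho aroyl group to the α-carbon to give 5-hydroxy-4-[2-(methoxymethoxy)-3-oxo-3-[3,4-bis(methoxymethoxy)phenyl]propanoyl]-2,6-bis(3-methylbut-2-enyl)-1,3-phenylene bis[3,4-bis(methoxymethoxy)benzoate] F5, in equilibrium with its cyclic hemiketal. Brief warming with NaOAc in AcOH at 80 °C, a buffered medium in which the acetals are expected to hold, would dehydrate the hemiketal to 3-(methoxymethoxy)-2-[3,4-bis(methoxymethoxy)phenyl]-6,8-bis(3-methylbut-2-enyl)-4-oxochromene-5,7-diyl bis[3,4-bis(methoxymethoxy)benzoate] F6. KOH in aqueous methanol at 60 °C under argon would then remove the two remaining esters, rejoining the route at 17.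

**Step 11.** The acid needed for acetal cleavage can also protonate a prenyl double bond, after which the neighbouring 7-OH (or 5-OH) closes a 2,2-dimethylchroman ring or methanol adds. The fallback changes the order of the last operations so that O7, the oxygen flanked by both prenyl groups, stays blocked during the acid step. It sets out from 16, which would be isolated instead of saponified. HCl in methanol would remove all five acetals while O7 is still an ester and O5 is tied up in the hydrogen bond to the C4 carbonyl, giving 3,5-dihydroxy-2-(3,4-dihydroxyphenyl)-6,8-bis(3-methylbut-2-enyl)-4-oxochromen-7-yl 3,4-dihydroxybenzoate F7. Saponification of F7 with degassed NaOH in aqueous methanol containing Na2S2O4 at 0 °C under argon, followed by acidification, would give the target 18.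

## Further compounds

F1 | step 6 | 4-hydroxy-6-[3-(methoxymethoxy)-2-oxopropyl]-3,5-bis(3-methylbut-2-enyl)pyran-2-one | COCOCC(=O)CC1=C(CC=C(C)C)C(O)=C(CC=C(C)C)C(=O)O1
F2 | step 5 | 2-(methoxymethoxy)acetaldehyde | COCOCC=O
F3 | step 5 | methyl 7-hydroxy-8-(methoxymethoxy)-3,5-dioxo-2,4-bis(3-methylbut-2-enyl)octanoate (mixture of diastereomers) | COCOCC(O)CC(=O)C(CC=C(C)C)C(=O)C(CC=C(C)C)C(=O)OC
F4 | step 10 | 2-[2-(methoxymethoxy)acetyl]-4,6-bis(3-methylbut-2-enyl)benzene-1,3,5-triyl tris[3,4-bis(methoxymethoxy)benzoate] | COCOCC(=O)c1c(OC(=O)c2ccc(OCOC)c(OCOC)c2)c(CC=C(C)C)c(OC(=O)c2ccc(OCOC)c(OCOC)c2)c(CC=C(C)C)c1OC(=O)c1ccc(OCOC)c(OCOC)c1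
F5 | step 10 | 5-hydroxy-4-[2-(methoxymethoxy)-3-oxo-3-[3,4-bis(methoxymethoxy)phenyl]propanoyl]-2,6-bis(3-methylbut-2-enyl)-1,3-phenylene bis[3,4-bis(methoxymethoxy)benzoate] (racemic) | COCOC(C(=O)c1ccc(OCOC)c(OCOC)c1)C(=O)c1c(O)c(CC=C(C)C)c(OC(=O)c2ccc(OCOC)c(OCOC)c2)c(CC=C(C)C)c1OC(=O)c1ccc(OCOC)c(OCOC)c1
F6 | step 10 | 3-(methoxymethoxy)-2-[3,4-bis(methoxymethoxy)phenyl]-6,8-bis(3-methylbut-2-enyl)-4-oxochromene-5,7-diyl bis[3,4-bis(methoxymethoxy)benzoate] | CC(C)=CCc1c(OC(=O)c4ccc(OCOC)c(OCOC)c4)c(CC=C(C)C)c2oc(-c3ccc(OCOC)c(OCOC)c3)c(OCOC)c(=O)c2c1OC(=O)c1ccc(OCOC)c(OCOC)c1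
F7 | step 11 | 3,5-dihydroxy-2-(3,4-dihydroxyphenyl)-6,8-bis(3-methylbut-2-enyl)-4-oxochromen-7-yl 3,4-dihydroxybenzoate | CC(C)=CCc1c(OC(=O)c4ccc(O)c(O)c4)c(CC=C(C)C)c2oc(-c3ccc(O)c(O)c3)c(O)c(=O)c2c1O
A1 | alternative 1 | 3,5,7-tris(methoxymethoxy)-2-[3,4-bis(methoxymethoxy)phenyl]-6,8-bis(3-methylbut-2-enyl)chromen-4-one | CC(C)=CCc1c(OCOC)c(CC=C(C)C)c2oc(-c3ccc(OCOC)c(OCOC)c3)c(OCOC)c(=O)c2c1OCOC
A2 | alternative 1 | 6,8-diiodo-3,5,7-tris(methoxymethoxy)-2-[3,4-bis(methoxymethoxy)phenyl]chromen-4-one | COCOc1ccc(cc1OCOC)-c1oc2c(I)c(OCOC)c(I)c(OCOC)c2c(=O)c1OCOC
A3 | alternative 1 | 4,4,5,5-tetramethyl-2-(3-methylbut-2-enyl)-1,3,2-dioxaborolane | CC(C)=CCB1OC(C)(C)C(C)(C)O1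
A4 | alternative 1 | quercetin, 3,5,7-trihydroxy-2-(3,4-dihydroxyphenyl)chromen-4-one | O=c1c(O)c(-c2ccc(O)c(O)c2)oc2cc(O)cc(O)c12
A5 | alternative 2 | racemic trans-3-hydroxy-5,7-bis(methoxymethoxy)-2-[3,4-bis(methoxymethoxy)phenyl]-6,8-bis(3-methylbut-2-enyl)chroman-4-one (one enantiomer drawn) | COCOc1ccc(cc1OCOC)[C@H]1Oc2c(CC=C(C)C)c(OCOC)c(CC=C(C)C)c(OCOC)c2C(=O)[C@@H]1O
A6 | alternative 2 | 2-[1-[3,4-bis(methoxymethoxy)phenyl]-2-oxoethoxy]-4,6-bis(methoxymethoxy)-3,5-bis(3-methylbut-2-enyl)benzaldehyde (racemic) | COCOc1ccc(cc1OCOC)C(C=O)Oc1c(CC=C(C)C)c(OCOC)c(CC=C(C)C)c(OCOC)c1C=O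
A7 | alternative 3 | 5,7-dihydroxy-2-[3,4-bis(methoxymethoxy)phenyl]-6,8-bis(3-methylbut-2-enyl)chromen-4-one | CC(C)=CCc1c(O)c(CC=C(C)C)c2oc(-c3ccc(OCOC)c(OCOC)c3)cc(=O)c2c1O
A8 | alternative 3 | 2-iodo-4,6-bis(3-methylbut-2-enyl)benzene-1,3,5-triyl triacetate | CC(=O)Oc1c(I)c(OC(C)=O)c(CC=C(C)C)c(OC(C)=O)c1CC=C(C)C
A9 | alternative 3 | 4-ethynyl-1,2-bis(methoxymethoxy)benzene | C#Cc1ccc(OCOC)c(OCOC)c1
A10 | alternative 3 | carbon monoxide | [C-]#[O+]
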